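The route rests on cutting the bond between the benzylic carbinol carbon C-7 and the aryloxy-bearing carbon C-8 of the guaiacylglycerol chain. The key step exploits the fact that C-8 lies between the ether oxygen and C-9: with C-9 raised to an N-acyloxazolidinone, C-8 is an enolisable glycolate α-carbon, and C-7 is the formyl carbon of vanillin. One magnesium-catalysed anti-aldol addition joins the aryloxyacetyl imide, which already carries the complete endo-6-aryl-3,7-dioxabicyclo[3.3.0]octan-2-one, to vanillin and sets C-7 and C-8 (erythro). Borohydride then lowers C-9 to CH2OH. The lactone half comes from a C2-symmetric dilactone by mono-arylation and exo-face hydride delivery.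

Key step: step 9

Remark: C-7, C-8 and C-9 denote the benzylic, aryloxy-bearing and hydroxymethyl carbons of the glycerol chain. Read from the SMILES, H-1, H-5 and H-6 of the dioxabicyclooctanone (C-2 = lactone C=O, C-6 = aryl-bearing carbon) are all cis (aryl on the concave face; 1R,5R,6R) and the glycerol unit is erythro (7R,8S). The phenol of vanillin is masked in the flask as its trimethylsilyl ether, so no separate protecting-group steps are planned for it.

**Route**

Step 1
Reactants: 1 (4S)-4-benzyl-1,3-oxazolidin-2-one (2 equiv); 2 succinyl chloride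
Product: 4 1,4-bis[(4S)-4-benzyl-2-oxo-1,3-oxazolidin-3-yl]butane-1,4-dione, via lithiated oxazolidinone 3 (not isolated)
Conditions: n-BuLi, THF, −78 °C; then 2, −78 → 0 °C
Reagents that add atoms: none
Why: Double N-acylation of the lithiated oxazolidinone by the diacid chloride (imide formation) should give the C2-symmetric bis-imide; no stereocentre is formed.

Step 2
Reactants: 4 bis-imide; 5 benzyl chloromethyl ether (2 equiv)
Product: 7 (2R,3R)-1,4-bis[(4S)-4-benzyl-2-oxo-1,3-oxazolidin-3-yl]-2,3-bis[(benzyloxy)methyl]butane-1,4-dione, via bis(titanium enolate) 6 (not isolated)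
Conditions: TiCl4 (2.2 equiv), i-Pr2NEt (2.4 equiv), CH2Cl2, 0 °C; then 5, 0 °C
Reagents that add atoms: none
Why: Auxiliary-controlled alkylation of titanium enolates (benzyloxymethylation) at both α-carbons, one molecule of 5 per carbon: each chelated (Z)-enolate of 6 should be attacked on the face opposite the 4-benzyl group of its own auxiliary, so both new centres are R and the C2-symmetric (2R,3R) isomer forms.

Step 3
Reactants: 7 bis(benzyloxymethyl) bis-imide
Product: 9 (1R,5R)-3,7-dioxabicyclo[3.3.0]octane-2,6-dione, via bis(hydroxymethyl) bis-imide 8 (not isolated)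
Conditions: H2 (1 atm), Pd(OH)2/C, EtOAc, rt; then Et3N (cat.), CH2Cl2, rt
Reagents that add atoms: none
Why: Hydrogenolysis of the two benzyl ethers followed by base-catalysed double lactonisation (5-exo-trig acyl transfer from each imide to the γ-hydroxyl of the other arm, auxiliary as leaving group) should give the cis-fused dilactone, which the meso diastereomer could not form; C-1 and C-5 are not touched.

Step 4
Reactants: 10 4-bromo-2,6-dimethoxyphenol
Product: 11 (4-bromo-2,6-dimethoxyphenoxy)(tert-butyl)dimethylsilane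
Conditions: TBSCl, imidazole, DMF, rt
Reagents that add atoms: tert-butyldimethylsilyl chloride, CC(C)(C)[Si](C)(C)Cl
Why: Silylation of the phenol (silyl ether protection) makes the aryl bromide compatible with the organolithium and Lewis acid steps.

Step 5
Reactants: 11 aryl bromide; 9 dilactone (1.5 equiv)
Product: 13 (1R,5R)-6-[4-(tert-butyldimethylsilyloxy)-3,5-dimethoxyphenyl]-6-hydroxy-3,7-dioxabicyclo[3.3.0]octan-2-one (anomer mixture), via aryllithium 12 (not isolated)
Conditions: n-BuLi, THF, −78 °C; then cannulate into 9, THF, −78 °C; AcOH quench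
Reagents that add atoms: none
Why: Bromine–lithium exchange and 1,2-addition of the aryllithium to a lactone carbonyl at −78 °C should stop at the hemiketal; the two carbonyls of C2-symmetric 9 are homotopic, so mono-addition gives one constitutional isomer, and excess 9 with inverse addition limits double addition.

Step 6
Reactants: 13 hemiketal
Product: 15 (1R,5R,6R)-6-[4-(tert-butyldimethylsilyloxy)-3,5-dimethoxyphenyl]-3,7-dioxabicyclo[3.3.0]octan-2-one, via oxocarbenium ion 14 (not isolated)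
Conditions: Et3SiH, BF3·OEt2, CH2Cl2, −78 → −40 °C
Reagents that add atoms: none
Why: Ionic hydrogenation of a lactol (silane and Lewis acid): BF3 should ionise the hemiketal to the aryl-stabilised oxocarbenium ion 14, and hydride adds to C-6 on the convex face of the cis-fused bicycle, which places H-6 cis to H-1 and H-5 and the aryl group on the concave face (6R).

Step 7
Reactants: 1 (4S)-4-benzyl-1,3-oxazolidin-2-one; 16 bromoacetyl bromide
Product: 18 (4S)-4-benzyl-3-(bromoacetyl)-1,3-oxazolidin-2-one, via sodium oxazolidinide 17 (not isolated)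
Conditions: NaH, THF, 0 °C; then 16, −78 °C
Reagents that add atoms: none
Why: N-acylation of the sodium salt of the oxazolidinone at the acyl bromide carbon, which reacts far faster than the CH2Br carbon at −78 °C; no stereocentre is formed.

Step 8
Reactants: 15 silyl-protected lactone; 18 bromoacetyl imide
Product: 20 (4S)-4-benzyl-3-({2,6-dimethoxy-4-[(1R,5R,6R)-2-oxo-3,7-dioxabicyclo[3.3.0]oct-6-yl]phenoxy}acetyl)-1,3-oxazolidin-2-one, via caesium phenolate 19 (not isolated)
Conditions: CsF, DMF, 0 °C → rt; then 18, rt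
Reagents that add atoms: none
Why: Fluoride-induced cleavage of the aryl silyl ether gives the phenolate in the flask, which is O-alkylated by the activated α-bromo imide (Williamson ether synthesis, SN2); no stereocentre is involved.

Step 9
Reactants: 20 aryloxyacetyl imide; 21 vanillin (1.3 equiv)
Product: 25 (4S)-4-benzyl-3-[(2R,3R)-2-{2,6-dimethoxy-4-[(1R,5R,6R)-2-oxo-3,7-dioxabicyclo[3.3.0]oct-6-yl]phenoxy}-3-hydroxy-3-(4-hydroxy-3-methoxyphenyl)propanoyl]-1,3-oxazolidin-2-one, via silylated vanillin 22 (not isolated), via magnesium enolate 23 (not isolated), via bis-silylated aldol adduct 24 (not isolated)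
Conditions: 21, TMSCl (3 equiv), Et3N (4 equiv), EtOAc, 0 °C; then 20, MgCl2 (20 mol%), rt; then aq. citric acid, THF, 0 °C
Reagents that add atoms: none
Why: MgCl2 and Et3N should enolise only the imide (two-point binding of Mg to both imide carbonyls) to the chelated (Z)-enolate 23, which adds to the silyl-masked aldehyde 22 through a closed boat transition state, while TMSCl silylates the magnesium aldolate so that Mg turns over; the closest known reaction type is the magnesium halide-catalysed direct anti-aldol reaction of chiral N-acyloxazolidinones with aromatic aldehydes. No ring is closed. C-8 is set by the auxiliary: its 4-benzyl group blocks one face of the chelated enolate, so the aldehyde carbon bonds to the opposite face (2R in the adduct, which is 8S in the target once C-9 is CH2OH, because the CIP ranks of C-7 and C-9 swap). C-7 is set by the boat arrangement of the Z-enolate and the aldehyde, which gives the anti (erythro, 3R) relationship. The step needs anti over syn selectivity, one enolate face and enolisation at the imide α-CH2 only; the chelating auxiliary, the non-enolisable aldehyde and the much lower acidity of the lactone α-hydrogen should secure these, and the phenol is kept out of play as its transient silyl ether.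

Step 10
Reactants: 25 aldol adduct
Product: 26 (1R,5R,6R)-6-(4-{[(1R,2S)-1,3-dihydroxy-1-(4-hydroxy-3-methoxyphenyl)propan-2-yl]oxy}-3,5-dimethoxyphenyl)-3,7-dioxabicyclo[3.3.0]octan-2-one (target)
Conditions: NaBH4 (4 equiv), THF/H2O (4:1), 0 °C; sat. NH4Cl
Reagents that add atoms: none
Why: Reductive removal of the oxazolidinone auxiliary with borohydride: the exocyclic imide carbonyl is much more electrophilic than the γ-lactone carbonyl, so C-9 should be reduced to CH2OH with release of 1 while the lactone, C-7 and C-8 stay untouched.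

**Compound list**

1 | (4S)-4-benzyl-1,3-oxazolidin-2-one | O=C1OC[C@H](Cc2ccccc2)N1 | starting material
2 | succinyl chloride | ClC(=O)CCC(=O)Cl | starting material
3 | lithium salt of 1 (lithiated oxazolidinone) | O=C1OC[C@H](Cc2ccccc2)N1[Li] | intermediate
4 | 1,4-bis[(4S)-4-benzyl-2-oxo-1,3-oxazolidin-3-yl]butane-1,4-dione | O=C1OC[C@H](Cc2ccccc2)N1C(=O)CCC(=O)N1[C@@H](Cc2ccccc2)COC1=O | intermediate
5 | benzyl chloromethyl ether | ClCOCc1ccccc1 | starting material
6 | bis(trichlorotitanium) (Z,Z)-dienolate of 4 | Cl[Ti](Cl)(Cl)O/C(N1[C@@H](Cc2ccccc2)COC1=O)=C\C=C(/O[Ti](Cl)(Cl)Cl)N1[C@@H](Cc2ccccc2)COC1=O | intermediate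
7 | (2R,3R)-1,4-bis[(4S)-4-benzyl-2-oxo-1,3-oxazolidin-3-yl]-2,3-bis[(benzyloxy)methyl]butane-1,4-dione | O=C1OC[C@H](Cc2ccccc2)N1C(=O)[C@@H](COCc1ccccc1)[C@H](COCc1ccccc1)C(=O)N1[C@@H](Cc2ccccc2)COC1=O | intermediate
8 | (2R,3R)-1,4-bis[(4S)-4-benzyl-2-oxo-1,3-oxazolidin-3-yl]-2,3-bis(hydroxymethyl)butane-1,4-dione | O=C1OC[C@H](Cc2ccccc2)N1C(=O)[C@@H](CO)[C@H](CO)C(=O)N1[C@@H](Cc2ccccc2)COC1=O | intermediate
9 | (1R,5R)-3,7-dioxabicyclo[3.3.0]octane-2,6-dione (cis-fused, C2-symmetric) | O=C1OC[C@@H]2C(=O)OC[C@H]12 | intermediate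
10 | 4-bromo-2,6-dimethoxyphenol | COc1cc(Br)cc(OC)c1O | starting material
11 | (4-bromo-2,6-dimethoxyphenoxy)(tert-butyl)dimethylsilane | COc1cc(Br)cc(OC)c1O[Si](C)(C)C(C)(C)C | intermediate
12 | [4-(tert-butyldimethylsilyloxy)-3,5-dimethoxyphenyl]lithium | COc1cc([Li])cc(OC)c1O[Si](C)(C)C(C)(C)C | intermediate
13 | (1R,5R)-6-[4-(tert-butyldimethylsilyloxy)-3,5-dimethoxyphenyl]-6-hydroxy-3,7-dioxabicyclo[3.3.0]octan-2-one (C-6 anomers) | COc1cc(cc(OC)c1O[Si](C)(C)C(C)(C)C)C1(O)OC[C@@H]2C(=O)OC[C@@H]21 | intermediate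
14 | cyclic oxocarbenium ion from 13 (hydroxytrifluoroborate salt) | COc1cc(cc(OC)c1O[Si](C)(C)C(C)(C)C)C1=[O+]C[C@@H]2C(=O)OC[C@@H]21.O[B-](F)(F)F | intermediate
15 | (1R,5R,6R)-6-[4-(tert-butyldimethylsilyloxy)-3,5-dimethoxyphenyl]-3,7-dioxabicyclo[3.3.0]octan-2-one (aryl endo; H-1, H-5, H-6 all cis) | COc1cc(cc(OC)c1O[Si](C)(C)C(C)(C)C)[C@@H]1OC[C@@H]2C(=O)OC[C@@H]21 | intermediate
16 | bromoacetyl bromide | BrCC(=O)Br | starting material
17 | sodium salt of 1 (sodium oxazolidinide) | O=C1OC[C@H](Cc2ccccc2)N1[Na] | intermediate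
18 | (4S)-4-benzyl-3-(bromoacetyl)-1,3-oxazolidin-2-one | O=C1OC[C@H](Cc2ccccc2)N1C(=O)CBr | intermediate
19 | caesium 2,6-dimethoxy-4-[(1R,5R,6R)-2-oxo-3,7-dioxabicyclo[3.3.0]oct-6-yl]phenolate | COc1cc(cc(OC)c1[O-])[C@@H]1OC[C@@H]2C(=O)OC[C@@H]21.[Cs+] | intermediate
20 | (4S)-4-benzyl-3-({2,6-dimethoxy-4-[(1R,5R,6R)-2-oxo-3,7-dioxabicyclo[3.3.0]oct-6-yl]phenoxy}acetyl)-1,3-oxazolidin-2-one | O=C1OC[C@H](Cc2ccccc2)N1C(=O)COc1c(OC)cc(cc1OC)[C@@H]1OC[C@@H]2C(=O)OC[C@@H]21 | intermediate
21 | vanillin (4-hydroxy-3-methoxybenzaldehyde) | COc1cc(C=O)ccc1O | starting material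
22 | 3-methoxy-4-(trimethylsilyloxy)benzaldehyde | COc1cc(C=O)ccc1O[Si](C)(C)C | intermediate
23 | chloromagnesium (Z)-enolate of 20 | Cl[Mg]O/C(=C\Oc1c(OC)cc(cc1OC)[C@@H]1OC[C@@H]2C(=O)OC[C@@H]21)N1[C@@H](Cc2ccccc2)COC1=O | intermediate
24 | bis(trimethylsilyl) ether of 25 (benzylic O and phenolic O silylated) | COc1cc(ccc1O[Si](C)(C)C)[C@@H](O[Si](C)(C)C)[C@H](C(=O)N1[C@@H](Cc2ccccc2)COC1=O)Oc1c(OC)cc(cc1OC)[C@@H]1OC[C@@H]2C(=O)OC[C@@H]21 | intermediate
25 | (4S)-4-benzyl-3-[(2R,3R)-2-{2,6-dimethoxy-4-[(1R,5R,6R)-2-oxo-3,7-dioxabicyclo[3.3.0]oct-6-yl]phenoxy}-3-hydroxy-3-(4-hydroxy-3-methoxyphenyl)propanoyl]-1,3-oxazolidin-2-one (anti aldol) | COc1cc(ccc1O)[C@@H](O)[C@H](C(=O)N1[C@@H](Cc2ccccc2)COC1=O)Oc1c(OC)cc(cc1OC)[C@@H]1OC[C@@H]2C(=O)OC[C@@H]21 | intermediate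
26 | (1R,5R,6R)-6-(4-{[(1R,2S)-1,3-dihydroxy-1-(4-hydroxy-3-methoxyphenyl)propan-2-yl]oxy}-3,5-dimethoxyphenyl)-3,7-dioxabicyclo[3.3.0]octan-2-one | COc1cc([C@@H](O)[C@H](CO)Oc2c(OC)cc([C@@H]3OC[C@@H]4C(=O)OC[C@@H]43)cc2OC)ccc1O | target

**Count**

Total steps: 10. Longest linear sequence: 8 (steps 1, 2, 3, 5, 6, 8, 9, 10); steps 4 and 7 are side branches.

**Steps most likely to fail**

Step 9. The α-aryloxy enolate may react with eroded anti/syn or facial selectivity (the ether oxygen can compete with the auxiliary carbonyl for magnesium), turnover may be slow with the electron-rich aldehyde, and retro-aldol may occur on desilylation. The fallback gives up the direct anti-aldol and uses the boron syn-aldol of the enantiomeric auxiliary followed by inversion at C-7. It sets out from 15. Desilylation and alkylation (CsF, DMF) with (4R)-4-benzyl-3-(bromoacetyl)-1,3-oxazolidin-2-one F1, made from purchased (4R)-4-benzyl-1,3-oxazolidin-2-one and 16 by the procedure of step 7, should give the (4R)-aryloxyacetyl imide F2. Enolisation with Bu2BOTf/i-Pr2NEt and addition to purchased 4-(benzyloxy)-3-methoxybenzaldehyde (closed chair transition state, dipole-opposed auxiliary) should give the (2R,3S)-syn aldol adduct F3. NaBH4 in aqueous THF should give the threo-(7S,8S) diol F4, and TBSCl/imidazole should silylate the primary hydroxyl to give the 9-O-silyl ether F5. A Mitsunobu reaction (4-nitrobenzoic acid, PPh3, DIAD) should invert C-7 to the (7R)-4-nitrobenzoate F6. K2CO3/MeOH (the lactone re-closes on neutralisation) should cleave the nitrobenzoate to the 9-O-silyl erythro alcohol F7, and TBAF should then give the O-benzyl erythro diol F8. Hydrogenolysis (H2, Pd/C, EtOAc) removes the benzyl ether and the route comes back at 26.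

Step 10. Hydride may also attack the γ-lactone (over-reduction) or the ring carbonyl of the auxiliary. The fallback separates cleavage and reduction. It sets out from 25: LiOH/H2O2 in THF/H2O at 0 °C, then acidification to pH 3 (which re-closes any opened lactone), should give (2R,3R)-2-{2,6-dimethoxy-4-[(1R,5R,6R)-2-oxo-3,7-dioxabicyclo[3.3.0]oct-6-yl]phenoxy}-3-hydroxy-3-(4-hydroxy-3-methoxyphenyl)propanoic acid F9. BH3·SMe2 in THF at 0 °C reduces the carboxylic acid in preference to the lactone, and the route comes back at 26.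

Step 5. The aryllithium may add twice (to the second lactone or to the ring-opened ketone) or enolise the dilactone. The fallback brings the aryl group in at the aldehyde oxidation level. It sets out from 9: DIBAL-H (1 equiv, CH2Cl2, −78 °C) should give the lactol (1R,5R)-6-hydroxy-3,7-dioxabicyclo[3.3.0]octan-2-one F10. The aryl Grignard reagent [4-(tert-butyldimethylsilyloxy)-3,5-dimethoxyphenyl]magnesium bromide F11, made from 11 and Mg, adds to its open hydroxy-aldehyde form to give the benzylic carbinol (3R,4R)-4-{[4-(tert-butyldimethylsilyloxy)-3,5-dimethoxyphenyl](hydroxy)methyl}-3-(hydroxymethyl)oxolan-2-one F12 as both carbinol epimers. MnO2 in CH2Cl2 oxidises only the benzylic alcohol, and the keto alcohol closes to the hemiketal, so the route comes back at 13.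

**Further compounds**

F1 | step 9 | (4R)-4-benzyl-3-(bromoacetyl)-1,3-oxazolidin-2-one | O=C1OC[C@@H](Cc2ccccc2)N1C(=O)CBr
F2 | step 9 | (4R)-4-benzyl-3-({2,6-dimethoxy-4-[(1R,5R,6R)-2-oxo-3,7-dioxabicyclo[3.3.0]oct-6-yl]phenoxy}acetyl)-1,3-oxazolidin-2-one | O=C1OC[C@@H](Cc2ccccc2)N1C(=O)COc1c(OC)cc(cc1OC)[C@@H]1OC[C@@H]2C(=O)OC[C@@H]21
F3 | step 9 | (4R)-4-benzyl-3-[(2R,3S)-3-[4-(benzyloxy)-3-methoxyphenyl]-2-{2,6-dimethoxy-4-[(1R,5R,6R)-2-oxo-3,7-dioxabicyclo[3.3.0]oct-6-yl]phenoxy}-3-hydroxypropanoyl]-1,3-oxazolidin-2-one (syn aldol) | COc1cc(ccc1OCc1ccccc1)[C@H](O)[C@H](C(=O)N1[C@H](Cc2ccccc2)COC1=O)Oc1c(OC)cc(cc1OC)[C@@H]1OC[C@@H]2C(=O)OC[C@@H]21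
F4 | step 9 | (1R,5R,6R)-6-(4-{[(1S,2S)-1-[4-(benzyloxy)-3-methoxyphenyl]-1,3-dihydroxypropan-2-yl]oxy}-3,5-dimethoxyphenyl)-3,7-dioxabicyclo[3.3.0]octan-2-one (threo) | COc1cc(ccc1OCc1ccccc1)[C@H](O)[C@H](CO)Oc1c(OC)cc(cc1OC)[C@@H]1OC[C@@H]2C(=O)OC[C@@H]21
F5 | step 9 | 9-O-tert-butyldimethylsilyl ether of F4 | COc1cc(ccc1OCc1ccccc1)[C@H](O)[C@H](CO[Si](C)(C)C(C)(C)C)Oc1c(OC)cc(cc1OC)[C@@H]1OC[C@@H]2C(=O)OC[C@@H]21
F6 | step 9 | (7R)-4-nitrobenzoate of the 9-O-silyl ether (C-7 inverted) | COc1cc(ccc1OCc1ccccc1)[C@@H](OC(=O)c1ccc(cc1)[N+](=O)[O-])[C@H](CO[Si](C)(C)C(C)(C)C)Oc1c(OC)cc(cc1OC)[C@@H]1OC[C@@H]2C(=O)OC[C@@H]21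
F7 | step 9 | 9-O-tert-butyldimethylsilyl ether of F8 (erythro, 7-OH free) | COc1cc(ccc1OCc1ccccc1)[C@@H](O)[C@H](CO[Si](C)(C)C(C)(C)C)Oc1c(OC)cc(cc1OC)[C@@H]1OC[C@@H]2C(=O)OC[C@@H]21
F8 | step 9 | (1R,5R,6R)-6-(4-{[(1R,2S)-1-[4-(benzyloxy)-3-methoxyphenyl]-1,3-dihydroxypropan-2-yl]oxy}-3,5-dimethoxyphenyl)-3,7-dioxabicyclo[3.3.0]octan-2-one (erythro, O-benzyl ether of 26) | COc1cc(ccc1OCc1ccccc1)[C@@H](O)[C@H](CO)Oc1c(OC)cc(cc1OC)[C@@H]1OC[C@@H]2C(=O)OC[C@@H]21
F9 | step 10 | (2R,3R)-2-{2,6-dimethoxy-4-[(1R,5R,6R)-2-oxo-3,7-dioxabicyclo[3.3.0]oct-6-yl]phenoxy}-3-hydroxy-3-(4-hydroxy-3-methoxyphenyl)propanoic acid | COc1cc(ccc1O)[C@@H](O)[C@H](C(=O)O)Oc1c(OC)cc(cc1OC)[C@@H]1OC[C@@H]2C(=O)OC[C@@H]21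
F10 | step 5 | (1R,5R)-6-hydroxy-3,7-dioxabicyclo[3.3.0]octan-2-one (lactol, C-6 anomers) | OC1OC[C@@H]2C(=O)OC[C@@H]21
F11 | step 5 | [4-(tert-butyldimethylsilyloxy)-3,5-dimethoxyphenyl]magnesium bromide | COc1cc([Mg]Br)cc(OC)c1O[Si](C)(C)C(C)(C)C
F12 | step 5 | (3R,4R)-4-{[4-(tert-butyldimethylsilyloxy)-3,5-dimethoxyphenyl](hydroxy)methyl}-3-(hydroxymethyl)oxolan-2-one (carbinol epimers) | COc1cc(cc(OC)c1O[Si](C)(C)C(C)(C)C)C(O)[C@H]1COC(=O)[C@H]1CO
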